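Everything rests on closing ring C last, at C4–C4a, rather than joining two flavans at C4–C8'. The feature exploited: C4 is benzylic to the trioxygenated ring D and the C3 hydroxyl is trans to ring D, so C3–C4 can be carried as a trans-epoxide already attached to C8' of catechin. In one operation an ortho carbon of ring A opens that epoxide at C4 with inversion, creating C4–C4a, ring C, the C4 stereocentre and the free C3–OH. The precursor is the perbenzylated threo C2 3,5-dibenzyloxyphenyl ether of this epoxide, bearing ring B on C2 and, as an added design element, a removable bromine on C6' that tempers and blocks ring D.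

Key step: step 11

Remark: the SMILES string is taken as binding, that is epiafzelechin-(4β→8)-catechin with (2R,3R), ring D β on C4 and (2'R,3'S). The upper flavan has rings A, C, B and atoms O1, C2–C8a, the lower catechin has rings D, F, E and primed atoms, and acyclic intermediates already carry the flavan numbers C2, C3, C4.

Step 1
Reactants: 1 (+)-catechin
Product: 2 tetra-O-benzylcatechin (both ring D and both ring E phenols benzylated, C3'–OH free)
Conditions: BnBr (4.4 equiv), K2CO3, DMF, 0 °C → rt
Reagents that add atoms: benzyl bromide, BrCc1ccccc1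
Why: Williamson etherification with a weak carbonate base alkylates only the four phenols, leaves the secondary C3' alcohol untouched and avoids the strongly basic conditions under which free-phenol flavans epimerise at C2'.

Step 2
Reactants: 2 tetra-O-benzylcatechin
Product: 3 penta-O-benzylcatechin (C3'–OBn as well)
Conditions: NaH, BnBr, DMF, 0 °C → rt
Reagents that add atoms: benzyl bromide, BrCc1ccccc1
Why: Williamson etherification of the secondary alkoxide is safe once no free phenol is left to open ring F, and it masks the one hydroxyl that would later interfere in the lithiation and Mitsunobu steps.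

Step 3
Reactants: 3 penta-O-benzylcatechin
Product: 4 8'-bromo-penta-O-benzylcatechin
Conditions: NBS (1.0 equiv), CH2Cl2, −78 °C → 0 °C
Reagents that add atoms: N-bromosuccinimide, O=C1CCC(=O)N1Br
Why: Electrophilic aromatic bromination of O-benzylated catechins with one equivalent of NBS at low temperature is known to go to C8' of the phloroglucinol-type ring D in preference to C6' and to the less activated ring E.

Step 4
Reactants: 4 8'-bromo-penta-O-benzylcatechin
Product: 6 penta-O-benzylcatechin-8'-carbaldehyde, via C8' aryllithium 5 (not isolated)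
Conditions: n-BuLi, THF, −78 °C; DMF, −78 °C → 0 °C; H2O
Reagents that add atoms: N,N-dimethylformamide, CN(C)C=O
Why: Bromine–lithium exchange at −78 °C outruns deprotonation of the benzyl ethers, and formylation of the aryllithium with DMF (Bouveault aldehyde synthesis) places the future C4 on C8' without regiochemical ambiguity.

Step 5
Reactants: 6 penta-O-benzylcatechin-8'-carbaldehyde
Product: 7 6'-bromo-penta-O-benzylcatechin-8'-carbaldehyde
Conditions: NBS (1.05 equiv), CH2Cl2, 0 °C → rt, dark
Reagents that add atoms: N-bromosuccinimide, O=C1CCC(=O)N1Br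
Why: Electrophilic aromatic bromination goes to C6', the only free and still triply oxygen-activated carbon of ring D (meta to the formyl group), and the halogen serves three purposes: it lowers the donor power of ring D inductively and by twisting both flanking benzyloxy groups out of conjugation so that the later C4 epoxide can be handled, it blocks the last nucleophilic carbon of ring D, and it leaves without an extra step in the final hydrogenolysis.

Step 6
Reactants: 7 6'-bromo-penta-O-benzylcatechin-8'-carbaldehyde; 8 1-[4-(benzyloxy)phenyl]ethanone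
Product: 9 (E)-enone with ring B on the C2 carbonyl, C3=C4, and C4 on C8'
Conditions: KOH, EtOH–THF, rt
Reagents that add atoms: none
Why: Claisen–Schmidt condensation of a non-enolisable aldehyde with an aryl methyl ketone gives the conjugated (E)-enone through E1cB dehydration, brings in C2, C3 and ring B in one operation, and touches no stereocentre because ring F carries no free phenol.

Step 7
Reactants: 9 (E)-enone
Product: 10 (E)-allylic alcohol, both C2 epimers
Conditions: i-Bu2AlH, toluene–CH2Cl2, −78 °C; aq potassium sodium tartrate; Et3N-deactivated SiO2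
Reagents that add atoms: none
Why: 1,2-Reduction of the enone by an aluminium hydride in an aprotic medium with a non-acidic work-up avoids conjugate reduction and solvolysis of the easily ionised diaryl allylic alcohol, and since no facial bias is expected both C2 epimers should form and are carried on together.

Step 8
Reactants: 10 (E)-allylic alcohol, both C2 epimers
Product: 11 erythro (2S,3S,4S)-epoxy alcohol
Conditions: Ti(OiPr)4 (cat.), L-(+)-DIPT, t-BuOOH (0.55 equiv), 4 Å MS, CH2Cl2, −20 °C; cold aq NaOH–NaCl; Et3N-deactivated SiO2
Reagents that add atoms: tert-butyl hydroperoxide, CC(C)(C)OO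
Why: Sharpless asymmetric epoxidation run as a kinetic resolution of the two C2 epimers: by the empirical rule for L-(+)-tartrate the (2R) epimer of 10 is the fast-reacting one and takes oxygen on the face that gives the erythro epoxy alcohol, so reagent control sets C3 and C4 and selects C2 (its descriptor becomes 2S only through a priority change), catalytic titanium with sieves limits opening of the bromine-tempered benzylic epoxide, and the unreacted (2S) epimer is separated and can be returned to 9 with MnO2.

Step 9
Reactants: 12 phloroglucinol
Product: 13 3,5-bis(benzyloxy)phenol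
Conditions: BnBr (2 equiv), K2CO3, DMF, rt
Reagents that add atoms: benzyl bromide, BrCc1ccccc1
Why: Williamson etherification with two equivalents of benzyl bromide gives a statistical mixture from which the dibenzyl ether is separated by chromatography, which is acceptable for a cheap symmetric triol off the main line.

Step 10
Reactants: 11 erythro (2S,3S,4S)-epoxy alcohol; 13 3,5-bis(benzyloxy)phenol
Product: 14 threo (2R,3R,4S) C2 aryl ether of the C3–C4 trans-epoxide
Conditions: PPh3, DIAD, toluene, 0 °C → rt; Et3N-deactivated SiO2
Reagents that add atoms: none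
Why: Mitsunobu etherification displaces the C2 oxyphosphonium group by the phenoxide with SN2 inversion and so turns the erythro alcohol into the threo ether, the electron-withdrawing epoxide next to C2 and the non-polar solvent disfavouring ionisation at the p-alkoxybenzylic carbon and the near-neutral medium sparing the epoxide.

Step 11
Reactants: 14 threo (2R,3R,4S) C2 aryl ether of the C3–C4 trans-epoxide
Product: 15 6'-bromo-octa-O-benzyl-epiafzelechin-(4β→8)-catechin with free C3–OH
Conditions: 1,1,1,3,3,3-hexafluoro-2-propanol (HFIP)–CH2Cl2 (4:1), 0.005 M, 0 °C → rt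
Reagents that add atoms: none
Why: HFIP hydrogen-bonds to the epoxide oxygen and polarises the C4–O bond, which is benzylic to the trioxygenated ring D, and an ortho carbon of the 3,5-dibenzyloxyphenyl ether (ring A) attacks C4 from the side opposite the oxygen, after which the Wheland intermediate loses a proton. This is the known intramolecular Friedel–Crafts epoxy-arene cyclisation of aryl 3-arylglycidyl ethers to trans-4-aryl-3-chromanols, applied here to a substrate with one more substituent at C2. Ring C closes in the 6-endo-tet mode, both epoxide carbons ending up in the new ring. The only new stereocentre, C4, is controlled by the (4S) epoxide carbon through inversion, which puts ring D β and trans to the released C3–OH while C2 and C3 keep all their bonds and hence the 2,3-cis relation; should the opening drift towards a ring D stabilised cation, closure anti to the C3 oxygen and peri strain with the C5 benzyloxy group favour the same epimer. The step needs attack at C4 rather than C3 (6-endo over 5-exo), which the benzylic activation by ring D secures, and intramolecular rather than intermolecular arylation, which high dilution, the equivalence of the two ring A ortho carbons and the bromine on C6' secure. The bromine also slows unassisted ionisation, so that a hydride shift to the ketone should not outrun ring closure.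

Step 12
Reactants: 15 6'-bromo-octa-O-benzyl-epiafzelechin-(4β→8)-catechin
Product: 16 gambiriin C
Conditions: H2 (1 atm), Pd(OH)2/C, NaOAc, THF–MeOH–H2O, rt
Reagents that add atoms: none
Why: Catalytic hydrogenolysis cleaves the eight benzyl ethers and the C6'–Br bond in one operation, NaOAc buffering the HBr that would otherwise threaten the acid-labile interflavan bond, while the pyran C–O bonds and all five stereocentres should be unaffected under one atmosphere of H2.

Compound list
1 | (+)-catechin, (2'R,3'S) | Oc1cc(O)c2c(c1)O[C@H](c1ccc(O)c(O)c1)[C@@H](O)C2 | starting material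
2 | tetra-O-benzylcatechin, C3'–OH free | O(Cc9ccccc9)c1cc(OCc9ccccc9)c2c(c1)O[C@H](c1ccc(OCc9ccccc9)c(OCc9ccccc9)c1)[C@@H](O)C2 | intermediate
3 | penta-O-benzylcatechin | O(Cc9ccccc9)c1cc(OCc9ccccc9)c2c(c1)O[C@H](c1ccc(OCc9ccccc9)c(OCc9ccccc9)c1)[C@@H](OCc9ccccc9)C2 | intermediate
4 | 8'-bromo-penta-O-benzylcatechin | Brc1c(OCc9ccccc9)cc(OCc9ccccc9)c2c1O[C@H](c1ccc(OCc9ccccc9)c(OCc9ccccc9)c1)[C@@H](OCc9ccccc9)C2 | intermediate
5 | 8'-lithio-penta-O-benzylcatechin (C8' aryllithium, not isolated) | [Li]c1c(OCc9ccccc9)cc(OCc9ccccc9)c2c1O[C@H](c1ccc(OCc9ccccc9)c(OCc9ccccc9)c1)[C@@H](OCc9ccccc9)C2 | intermediate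
6 | penta-O-benzylcatechin-8'-carbaldehyde | O=Cc1c(OCc9ccccc9)cc(OCc9ccccc9)c2c1O[C@H](c1ccc(OCc9ccccc9)c(OCc9ccccc9)c1)[C@@H](OCc9ccccc9)C2 | intermediate
7 | 6'-bromo-penta-O-benzylcatechin-8'-carbaldehyde | O=Cc1c(OCc9ccccc9)c(Br)c(OCc9ccccc9)c2c1O[C@H](c1ccc(OCc9ccccc9)c(OCc9ccccc9)c1)[C@@H](OCc9ccccc9)C2 | intermediate
8 | 1-[4-(benzyloxy)phenyl]ethanone | CC(=O)c1ccc(OCc2ccccc2)cc1 | starting material
9 | (E)-1-[4-(benzyloxy)phenyl]-3-(6'-bromo-penta-O-benzylcatechin-8'-yl)prop-2-en-1-one | O(Cc9ccccc9)c1ccc(C(=O)/C=C/c3c(OCc9ccccc9)c(Br)c(OCc9ccccc9)c4c3O[C@H](c3ccc(OCc9ccccc9)c(OCc9ccccc9)c3)[C@@H](OCc9ccccc9)C4)cc1 | intermediate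
10 | (E)-allylic alcohol from 9, both C2 epimers | O(Cc9ccccc9)c1ccc(C(O)/C=C/c3c(OCc9ccccc9)c(Br)c(OCc9ccccc9)c4c3O[C@H](c3ccc(OCc9ccccc9)c(OCc9ccccc9)c3)[C@@H](OCc9ccccc9)C4)cc1 | intermediate
11 | erythro (2S,3S,4S)-epoxy alcohol: C2–OH bearing ring B, C3–C4 trans-epoxide bearing ring D | O(Cc9ccccc9)c1ccc([C@H](O)[C@@H]2O[C@H]2c3c(OCc9ccccc9)c(Br)c(OCc9ccccc9)c4c3O[C@H](c3ccc(OCc9ccccc9)c(OCc9ccccc9)c3)[C@@H](OCc9ccccc9)C4)cc1 | intermediate
12 | phloroglucinol | Oc1cc(O)cc(O)c1 | starting material
13 | 3,5-bis(benzyloxy)phenol | Oc1cc(OCc2ccccc2)cc(OCc2ccccc2)c1 | intermediate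
14 | threo (2R,3R,4S) C2 3,5-bis(benzyloxy)phenyl ether of the C3–C4 trans-epoxide (key-step precursor) | O(Cc9ccccc9)c1ccc([C@@H](Oc3cc(OCc9ccccc9)cc(OCc9ccccc9)c3)[C@@H]2O[C@H]2c3c(OCc9ccccc9)c(Br)c(OCc9ccccc9)c4c3O[C@H](c3ccc(OCc9ccccc9)c(OCc9ccccc9)c3)[C@@H](OCc9ccccc9)C4)cc1 | intermediate
15 | 6'-bromo-octa-O-benzyl-epiafzelechin-(4β→8)-catechin, (2R,3R), 2,3-cis-3,4-trans, free C3–OH (key-step product) | O(Cc9ccccc9)c1ccc([C@H]2Oc3cc(OCc9ccccc9)cc(OCc9ccccc9)c3[C@H](c3c(OCc9ccccc9)c(Br)c(OCc9ccccc9)c4c3O[C@H](c3ccc(OCc9ccccc9)c(OCc9ccccc9)c3)[C@@H](OCc9ccccc9)C4)[C@H]2O)cc1 | intermediate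
16 | gambiriin C, epiafzelechin-(4β→8)-catechin | Oc1ccc([C@H]2Oc3cc(O)cc(O)c3[C@H](c3c(O)cc(O)c4c3O[C@H](c3ccc(O)c(O)c3)[C@@H](O)C4)[C@H]2O)cc1 | target

Total step count: 12. Longest linear sequence: 11 (steps 1–8 and 10–12, from (+)-catechin).

Steps most likely to fail

Step 11. Ionisation at C4 may run ahead of C–C bond formation. A 1,2-hydride shift from C3, capture by the solvent or closure from the wrong face could then compete. The need to place ring B pseudo-axially in the anti-opening geometry may also slow the closure. The fallback separates epoxide opening from ring closure. Setting out from 14, benzyl mercaptan with LiClO4 in MeCN–CH2Cl2 at 0 °C should open the epoxide at the benzylic C4 in the anti sense, giving the storable C4 benzyl sulfide with free C3 hydroxyl F1. The thiophilic salt AgBF4 in CH2Cl2–THF at −40 °C then abstracts the sulfide, a known non-acidic way to generate C4 cations in flavan-3-ol chemistry. Ring A should trap the cation anti to the C3 oxygen, which comes back to the route at 15.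

Step 8. The tetravalent titanium alkoxide may assist ionisation of the doubly activated allylic alcohol, leading to epimerisation or 1,3-transposition. It may also assist opening of the newly formed benzylic epoxide by isopropoxide or tert-butanol, and the bulky ring D may erode the rate discrimination between the two epimers. The fallback moves the oxidation to the enone, where conditions are basic and the carbonyl group stabilises the epoxide. Setting out from 9, Juliá–Colonna epoxidation (poly-L-leucine, urea–H2O2, DBU, THF, rt), a reaction known for polyoxygenated chalcones, should give the (3R,4S) trans-epoxy ketone F2. Chelation-controlled reduction with Zn(BH4)2 (Et2O–THF, −20 °C), known to be erythro-selective for α,β-epoxy ketones, comes back to the route at 11. This path also avoids setting half of the material aside.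

Step 10. The oxyphosphonium group sits on a p-alkoxybenzylic carbon. Partial ionisation with erosion of the inversion, or C-alkylation of the ambident phloroglucinol-type phenoxide, may therefore compete with clean SN2 displacement. The fallback forms the ether bond at the aryl carbon instead, so that C2 never carries a leaving group. It sets out from the slow-reacting (2S) epimer of 10 recovered in step 8, which already has the C2–O geometry of 14. Shi epoxidation with the enantiomer of the fructose-derived ketone (KHSO5, K2CO3, MeCN–dimethoxymethane–H2O, 0 °C) should give, under reagent control, the threo (2R,3S,4S) epoxy alcohol F3. Chan–Lam-type O-arylation follows with potassium 3,5-bis(benzyloxy)phenyltrifluoroborate F4, made from the commercial boronic acid and KHF2, under Cu(OAc)2 catalysis (DMAP, 4 Å MS, O2, CH2Cl2, rt). This retains C2 and comes back to the route at 14.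

Further compounds
F1 | step 11 | C4 benzyl sulfide from anti opening of 14, free C3–OH, C2 aryl ether unchanged | O(Cc9ccccc9)c1ccc([C@@H](Oc3cc(OCc9ccccc9)cc(OCc9ccccc9)c3)[C@H](O)[C@H](SCc9ccccc9)c3c(OCc9ccccc9)c(Br)c(OCc9ccccc9)c4c3O[C@H](c3ccc(OCc9ccccc9)c(OCc9ccccc9)c3)[C@@H](OCc9ccccc9)C4)cc1
F2 | step 8 | (3R,4S) trans-epoxy ketone from 9 | O(Cc9ccccc9)c1ccc(C(=O)[C@@H]2O[C@H]2c3c(OCc9ccccc9)c(Br)c(OCc9ccccc9)c4c3O[C@H](c3ccc(OCc9ccccc9)c(OCc9ccccc9)c3)[C@@H](OCc9ccccc9)C4)cc1
F3 | step 10 | threo (2R,3S,4S)-epoxy alcohol | O(Cc9ccccc9)c1ccc([C@@H](O)[C@@H]2O[C@H]2c3c(OCc9ccccc9)c(Br)c(OCc9ccccc9)c4c3O[C@H](c3ccc(OCc9ccccc9)c(OCc9ccccc9)c3)[C@@H](OCc9ccccc9)C4)cc1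
F4 | step 10 | potassium 3,5-bis(benzyloxy)phenyltrifluoroborate | [K+].F[B-](F)(F)c1cc(OCc2ccccc2)cc(OCc2ccccc2)c1
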